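The readings were computed from invented constants; the scatter is artificial.

**One-step world.** In a one-step world each starting material consumed becomes target. This gas-fed flask has other exits, so its turnovers are counted exit by exit.

the same everywhere: gas phase 32 mM (held); catalyst 62 µM
- cedar: starting material 0.050 M; protic impurity 0.050 M; run made earlier
- larch: starting material 0.20 M; protic impurity 0.050 M; run made earlier
- flask: starting material 0.10 M; protic impurity 0.0500 M; time 4.0 min

| run | time / min | target / % |
|---|---|---|
| cedar | 0.417 | 10.5 |
| cedar | 0.667 | 15.8 |
| cedar | 1.33 | 27.0 |
| cedar | 2.50 | 30.7 |
| cedar | 5.00 | 30.0 |
| larch | 0.417 | 4.6 |
| larch | 0.667 | 10.9 |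
| larch | 1.33 | 21.6 |
| larch | 2.50 | 39.0 |
| larch | 5.00 | 53.8 |

(scatter of a reading: 1 percentage point)

* target at 4.0 min, in percent of the starting material charged
* concentration of dissolved gas in solution at 25 s, in percent of saturation
* the change that raises the amount of target at 4.0 min, in percent of the starting material charged most ("none" if none brings more than 2 percentage points) (Friday's / Saturday's / Thursday's / none)
* amount of target at 4.0 min, in percent of the starting material charged, after Friday's

- Friday's: doubling the transfer coefficient of the gas phase, all else as stated
- Saturday's: doubling the amount of catalyst, all else as stated
- Thursday's: doubling the saturation concentration of gas phase, all else as stated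

- at the start none of the gas is dissolved
- the numbers in the tables scatter by 1 percentage point (one standard deviation)
- on the list of suspects stand: gas phase <-> dissolved gas; starting material + dissolved gas + catalyst -> catalyst + target; starting material + protic impurity -> quenched substrate; starting material + dissolved gas -> uncatalysed product

**The toll.** Quenching spends protic impurity one for one with starting material, so the impurity can claim at most c(protic impurity)/c(starting material) of a charge: 25.0% in larch, 50.0% in the flask.

**The split.** Take larch's last reading, 53.8%, as finished and its toll as paid in full. That gives 71.7%: the target split, target made per starting material that escapes quenching, a selectivity between the gas routes. Applied to the flask, the split gives 35.9% target.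

**Weak link.** The full toll is the weak link. Cedar's toll is 100%, yet it shows 30.0% target, so impurity survived there. By the split, 41.8% of cedar's charge took the gas routes, and with equal charges that share of impurity remained. If dissolved gas holds level, c(protic impurity) falls exponentially with gas-route turnover, by a factor e per 0.0240 M. The flask's gas routes turn over at least 0.0500 M, which by this reckoning leaves 12.4% of its impurity. My reforged figure is therefore 40.3% target.

**The forecast.** It gives 42.5% target, Saturday's as the best change and 48% after Friday's, holding that “impurity quenching wastes much substrate”. For dissolved gas it gives 38% of saturation at 25 s. Its target figure stands above my 40.3%.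

**The flask.** The flask gives 38.2% target, Saturday's as the best change, worth 9.4 percentage points, and 40.3% after Friday's. Its dissolved gas stands at 41.1% of saturation at 25 s.

    gas phase ⇌ dissolved gas, rate k1*(csat - [dissolved gas]) (kL = 0.0425 s⁻¹)
    starting material + dissolved gas + catalyst → catalyst + target (k = 8520 L² mol⁻² s⁻¹)
    starting material + protic impurity → quenched substrate (k = 0.469 L mol⁻¹ s⁻¹)
    starting material + dissolved gas → uncatalysed product (k = 0.229 L mol⁻¹ s⁻¹)

**At rest.** By 4.0 min the flask has quenched 44.8%, less than its toll of 50.0%, and its own split, from target and uncatalysed product, is 69.8%. A neighbour with 0.20 M of protic impurity quenches 90.4%, so the split leaves it 6.88% target, against its simulated 6.71%. In the flask, starting material, the limiting reagent, has 0.45% left at 4.00 min, worth 0.32 points of target by the split. At 40.0 min target stands at 38.5%, protic impurity at 10.3% of its charge, and dissolved gas has risen from 0.0314 M to 0.0320 M.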